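**Retrosynthetic overview**

1. Target 23 (14-hydroxy-3-isobutyryloxygermacra-4,9,11(13)-triene-12,8:15,6-diolide) ⇒ silyl ether 22 ⇒ open ester 20 by tandem ring-closing metathesis: C4=C5 (butenolide) first, then C9=C10 (ten-membered ring).
2. 20 ⇒ C6–O ester bond: Mitsunobu esterification, with inversion at C6, of lactone alcohol 8 with acid 19.
3. 19 ⇒ C3–O bond and C3 stereocentre by an enantioconvergent Lewis-base acyloxylation of racemic Morita–Baylis–Hillman (MBH) carbonate 16 with isobutyric acid; 16 from 2-methylidenepropane-1,3-diol (Claisen) and tert-butyl acrylate (MBH).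
4. 8 ⇒ zinc Barbier allylation of acrolein with bromobutenolide 6 (sets C7 and C6); 6 ⇒ esterification and metathesis of dienol 3, whose C8–O stereocentre comes from iridium-catalysed allylic hydroxylation of sorbyl carbonate 2.
5. Ring order: 12,8-lactone (steps 4–5) → 15,6-butenolide → ten-membered carbocycle (both in step 13).

Assumption: germacrane numbering is used (lactones C12–O–C8 and C15–O–C6, ester at C3, CH2OH = C14); the given SMILES then corresponds to (3S,6R,7S,8R), with C9=C10 E by CIP (ring carbons cis) and the butenolide C4=C5 trans within the ten-membered ring.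

**Route**

Step 1
Reactants: 1 (2E,4E)-hexa-2,4-dien-1-ol
Product: 2 (2E,4E)-hexa-2,4-dien-1-yl methyl carbonate
Conditions: ClCO2Me, pyridine, CH2Cl2, 0 °C
Reagents that add atoms: methyl chloroformate COC(=O)Cl
Why: Alkoxycarbonylation of a primary allylic alcohol installs the carbonate leaving group needed for π-allyl formation.

Step 2
Reactants: 2 (2E,4E)-hexa-2,4-dien-1-yl methyl carbonate
Product: 3 (3S,4E)-hexa-1,4-dien-3-ol
Conditions: [Ir(cod)Cl]2 (2 mol %), (Sa,S,S)-O,O′-(1,1′-binaphthyl-2,2′-diyl)-N,N-bis(1-phenylethyl)phosphoramidite (4 mol %), TBD (8 mol %), KHCO3 (2 equiv), CH2Cl2/H2O, rt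
Reagents that add atoms: water O
Why: Iridium-catalysed enantioselective allylic substitution with hydrogencarbonate as hydroxide carrier (decarboxylation after C–O bond formation) attacks the internal terminus of the dienyl-substituted allyl complex, giving the branched bis-allylic alcohol with the E-propenyl group intact; the ligand antipode fixes 3S (the mirror-image ligand is taken if the facial sense for this dienyl substrate proves opposite), and this carbon becomes C8.

Step 3
Reactants: 3 (3S,4E)-hexa-1,4-dien-3-ol; 4 2-(bromomethyl)prop-2-enoic acid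
Product: 5 (3S,4E)-hexa-1,4-dien-3-yl 2-(bromomethyl)prop-2-enoate
Conditions: DIC, DMAP (5 mol %), CH2Cl2, −20 → 0 °C
Reagents that add atoms: none
Why: Carbodiimide (Steglich) esterification at low temperature with only catalytic DMAP leaves the allylic bromide and the carbinol stereocentre untouched.

Step 4
Reactants: 5 (3S,4E)-hexa-1,4-dien-3-yl 2-(bromomethyl)prop-2-enoate
Product: 6 (5R)-3-(bromomethyl)-5-[(1E)-prop-1-en-1-yl]furan-2(5H)-one
Conditions: second-generation Grubbs catalyst RuCl2(H2IMes)(PCy3)(=CHPh) (5 mol %), CH2Cl2 (10 mM), 40 °C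
Reagents that add atoms: none
Why: Ring-closing metathesis between the terminal vinyl group and the 1,1-disubstituted acrylate closes the butenolide, while the internal propenyl group initiates much more slowly; the stereocentre is retained (5R by CIP after the priority change).

Step 5
Reactants: 6 (5R)-3-(bromomethyl)-5-[(1E)-prop-1-en-1-yl]furan-2(5H)-one; 7 prop-2-enal
Product: 8 (4R,5R)-4-[(1S)-1-hydroxyprop-2-en-1-yl]-3-methylidene-5-[(1E)-prop-1-en-1-yl]oxolan-2-one
Conditions: Zn dust, THF/sat. aq NH4Cl, 0 °C → rt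
Reagents that add atoms: none
Why: Zinc-mediated Barbier (Dreiding–Schmidt type) γ-allylation: the zinc dienolate attacks through C4 anti to the propenyl group (trans lactone, sets C7), and a closed Zimmerman–Traxler chair with the ring-fixed E-type allyl geometry gives the anti carbinol (1S), the C6 epimer that the invertive esterification in step 12 requires.

Step 6
Reactants: 9 2-methylidenepropane-1,3-diol
Product: 10 2-{[(tert-butyldiphenylsilyl)oxy]methyl}prop-2-en-1-ol
Conditions: NaH (1.0 equiv), THF, 0 °C → rt; TBDPSCl (1.0 equiv)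
Reagents that add atoms: tert-butyldiphenylsilyl chloride CC(C)(C)[Si](Cl)(c1ccccc1)c1ccccc1
Why: Monosilylation of a symmetric diol through its sparingly soluble monosodium alkoxide, which suppresses bis-silylation.

Step 7
Reactants: 10 2-{[(tert-butyldiphenylsilyl)oxy]methyl}prop-2-en-1-ol; 11 ethyl vinyl ether
Product: 13 4-{[(tert-butyldiphenylsilyl)oxy]methyl}pent-4-enal, via allyl vinyl ether 12 (not isolated)
Conditions: 11 (solvent), Hg(OAc)2 (10 mol %), reflux; evaporate; PhMe, 170 °C (sealed tube)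
Reagents that add atoms: none
Why: Mercury-catalysed transvinylation followed by thermal Claisen rearrangement ([3,3] shift through a chair) gives the γ,δ-unsaturated aldehyde and the 1,1-disubstituted olefin that later becomes C10.

Step 8
Reactants: 13 4-{[(tert-butyldiphenylsilyl)oxy]methyl}pent-4-enal; 14 tert-butyl prop-2-enoate
Product: 15 racemic tert-butyl 7-[(tert-butyldiphenylsilyl)oxy]-3-hydroxy-2,6-dimethylideneheptanoate
Conditions: DABCO (1.0 equiv), 14 (3 equiv), 1,4-dioxane/H2O (1:1), rt, 72 h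
Reagents that add atoms: none
Why: Morita–Baylis–Hillman reaction of an aliphatic aldehyde with an acrylate builds the C3–C4 bond; the alcohol is deliberately racemic because C3 is set in step 10.

Step 9
Reactants: 15 racemic tert-butyl 7-[(tert-butyldiphenylsilyl)oxy]-3-hydroxy-2,6-dimethylideneheptanoate
Product: 16 racemic tert-butyl 3-[(tert-butoxycarbonyl)oxy]-7-[(tert-butyldiphenylsilyl)oxy]-2,6-dimethylideneheptanoate
Conditions: Boc2O (1.3 equiv), DMAP (10 mol %), CH2Cl2, 0 °C → rt
Reagents that add atoms: di-tert-butyl dicarbonate CC(C)(C)OC(=O)OC(=O)OC(C)(C)C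
Why: DMAP-catalysed carbonate formation turns the hydroxyl into the self-immolative leaving group used in Lewis-base allylic substitution.

Step 10
Reactants: 16 racemic tert-butyl 3-[(tert-butoxycarbonyl)oxy]-7-[(tert-butyldiphenylsilyl)oxy]-2,6-dimethylideneheptanoate; 17 2-methylpropanoic acid
Product: 18 tert-butyl (3S)-7-[(tert-butyldiphenylsilyl)oxy]-2,6-dimethylidene-3-[(2-methylpropanoyl)oxy]heptanoate
Conditions: (DHQD)2PHAL (10 mol %), 17 (1.5 equiv), PhMe, 4 Å MS, 30 °C
Reagents that add atoms: none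
Why: Proposed new method: the chiral tertiary amine adds SN2′ to the acrylate CH2 of either enantiomer of 16, the carbonate leaves as CO2 and tert-butoxide (which deprotonates 17), and the isobutyrate then adds SN2′ at C3 of the now achiral allylammonium enoate under control of the alkaloid, so the racemate funnels into (3S)-18 and the C3 stereocentre is set in the C–O bond-forming event (the pseudoenantiomeric (DHQ)2PHAL is used if the sense is opposite); the closest known reaction type is the cinchona-alkaloid-catalysed asymmetric allylic substitution of MBH carbonates with water, alcohols, peroxides, amines and carbon acids, which has not been shown with carboxylic acids as O-nucleophiles on β-alkyl carbonates.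

Step 11
Reactants: 18 tert-butyl (3S)-7-[(tert-butyldiphenylsilyl)oxy]-2,6-dimethylidene-3-[(2-methylpropanoyl)oxy]heptanoate
Product: 19 (3S)-7-[(tert-butyldiphenylsilyl)oxy]-2,6-dimethylidene-3-[(2-methylpropanoyl)oxy]heptanoic acid
Conditions: TFA/CH2Cl2 (1:4), 0 °C, 2 h
Reagents that add atoms: none
Why: Acidolysis of the tert-butyl ester (E1 loss of isobutene) spares the secondary isobutyrate, the TBDPS ether and the inductively deactivated 1,1-disubstituted olefin at 0 °C.

Step 12
Reactants: 8 (4R,5R)-4-[(1S)-1-hydroxyprop-2-en-1-yl]-3-methylidene-5-[(1E)-prop-1-en-1-yl]oxolan-2-one; 19 (3S)-7-[(tert-butyldiphenylsilyl)oxy]-2,6-dimethylidene-3-[(2-methylpropanoyl)oxy]heptanoic acid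
Product: 20 (1R)-1-{(2R,3R)-4-methylidene-5-oxo-2-[(1E)-prop-1-en-1-yl]oxolan-3-yl}prop-2-en-1-yl (3S)-7-[(tert-butyldiphenylsilyl)oxy]-2,6-dimethylidene-3-[(2-methylpropanoyl)oxy]heptanoate
Conditions: PPh3 (1.5 equiv) and DIAD (1.5 equiv) premixed in THF at 0 °C; then 19 (1.3 equiv), then 8; 0 °C → rt
Reagents that add atoms: none
Why: Mitsunobu esterification: SN2 displacement of the alkoxyphosphonium salt of 8 by the carboxylate of 19 forms the C6–O bond with inversion (1S → 1R), giving the target C6 configuration; the betaine is pre-formed so that no free phosphine meets the allylic isobutyrate.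

Step 13
Reactants: 20 (1R)-1-{(2R,3R)-4-methylidene-5-oxo-2-[(1E)-prop-1-en-1-yl]oxolan-3-yl}prop-2-en-1-yl (3S)-7-[(tert-butyldiphenylsilyl)oxy]-2,6-dimethylidene-3-[(2-methylpropanoyl)oxy]heptanoate
Product: 22 (3S,6R,7S,8R)-14-[(tert-butyldiphenylsilyl)oxy]-3-[(2-methylpropanoyl)oxy]germacra-4,9,11(13)-triene-12,8:15,6-diolide, via butenolide 21 (not isolated)
Conditions: second-generation Hoveyda–Grubbs catalyst RuCl2(H2IMes)(=CH-C6H4-2-OiPr) (10 mol %), 1,4-benzoquinone (20 mol %), PhMe (1 mM), 60 °C, 3 h; second 10 mol % of catalyst, 110 °C, 12 h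
Reagents that add atoms: none
Why: Tandem ring-closing metathesis: the carbene loads on the only terminal vinyl group and closes the butenolide with the acrylate (21), then at higher temperature and high dilution the propenyl group and the 1,1-disubstituted olefin close the ten-membered ring with loss of propene; the medium ring favours the C9=C10 olefin with cis ring carbons, the trans disposition on the lactone disfavours the competing cyclopentene closure, and no stereocentre is touched.

Step 14
Reactants: 22 (3S,6R,7S,8R)-14-[(tert-butyldiphenylsilyl)oxy]-3-[(2-methylpropanoyl)oxy]germacra-4,9,11(13)-triene-12,8:15,6-diolide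
Product: 23 (3S,6R,7S,8R)-14-hydroxy-3-[(2-methylpropanoyl)oxy]germacra-4,9,11(13)-triene-12,8:15,6-diolide
Conditions: HF·pyridine, pyridine, THF, 0 °C → rt
Reagents that add atoms: none
Why: Buffered fluoride desilylation (Si–F bond formation) frees the primary allylic alcohol without touching the isobutyrate, the two lactones or the exocyclic methylene.

**Compound list**

1 | (2E,4E)-hexa-2,4-dien-1-ol | C/C=C/C=C/CO | starting material
2 | (2E,4E)-hexa-2,4-dien-1-yl methyl carbonate | C/C=C/C=C/COC(=O)OC | intermediate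
3 | (3S,4E)-hexa-1,4-dien-3-ol | O[C@@H](C=C)/C=C/C | intermediate
4 | 2-(bromomethyl)prop-2-enoic acid | C=C(CBr)C(=O)O | starting material
5 | (3S,4E)-hexa-1,4-dien-3-yl 2-(bromomethyl)prop-2-enoate | C=C(CBr)C(=O)O[C@@H](C=C)/C=C/C | intermediate
6 | (5R)-3-(bromomethyl)-5-[(1E)-prop-1-en-1-yl]furan-2(5H)-one | BrCC1=C[C@@H](/C=C/C)OC1=O | intermediate
7 | prop-2-enal | C=CC=O | starting material
8 | (4R,5R)-4-[(1S)-1-hydroxyprop-2-en-1-yl]-3-methylidene-5-[(1E)-prop-1-en-1-yl]oxolan-2-one | C=C1C(=O)O[C@H](/C=C/C)[C@H]1[C@@H](O)C=C | intermediate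
9 | 2-methylidenepropane-1,3-diol | C=C(CO)CO | starting material
10 | 2-{[(tert-butyldiphenylsilyl)oxy]methyl}prop-2-en-1-ol | C=C(CO)CO[Si](c1ccccc1)(c1ccccc1)C(C)(C)C | intermediate
11 | ethyl vinyl ether | C=COCC | starting material
12 | tert-butyl({2-[(ethenyloxy)methyl]prop-2-en-1-yl}oxy)diphenylsilane | C=COCC(=C)CO[Si](c1ccccc1)(c1ccccc1)C(C)(C)C | intermediate
13 | 4-{[(tert-butyldiphenylsilyl)oxy]methyl}pent-4-enal | O=CCCC(=C)CO[Si](c1ccccc1)(c1ccccc1)C(C)(C)C | intermediate
14 | tert-butyl prop-2-enoate | C=CC(=O)OC(C)(C)C | starting material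
15 | racemic tert-butyl 7-[(tert-butyldiphenylsilyl)oxy]-3-hydroxy-2,6-dimethylideneheptanoate | C=C(C(O)CCC(=C)CO[Si](c1ccccc1)(c1ccccc1)C(C)(C)C)C(=O)OC(C)(C)C | intermediate
16 | racemic tert-butyl 3-[(tert-butoxycarbonyl)oxy]-7-[(tert-butyldiphenylsilyl)oxy]-2,6-dimethylideneheptanoate | C=C(C(OC(=O)OC(C)(C)C)CCC(=C)CO[Si](c1ccccc1)(c1ccccc1)C(C)(C)C)C(=O)OC(C)(C)C | intermediate
17 | 2-methylpropanoic acid | CC(C)C(=O)O | starting material
18 | tert-butyl (3S)-7-[(tert-butyldiphenylsilyl)oxy]-2,6-dimethylidene-3-[(2-methylpropanoyl)oxy]heptanoate | CC(C)C(=O)O[C@@H](CCC(=C)CO[Si](c1ccccc1)(c1ccccc1)C(C)(C)C)C(=C)C(=O)OC(C)(C)C | intermediate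
19 | (3S)-7-[(tert-butyldiphenylsilyl)oxy]-2,6-dimethylidene-3-[(2-methylpropanoyl)oxy]heptanoic acid | CC(C)C(=O)O[C@@H](CCC(=C)CO[Si](c1ccccc1)(c1ccccc1)C(C)(C)C)C(=C)C(=O)O | intermediate
20 | (1R)-1-{(2R,3R)-4-methylidene-5-oxo-2-[(1E)-prop-1-en-1-yl]oxolan-3-yl}prop-2-en-1-yl (3S)-7-[(tert-butyldiphenylsilyl)oxy]-2,6-dimethylidene-3-[(2-methylpropanoyl)oxy]heptanoate | C=C1C(=O)O[C@H](/C=C/C)[C@H]1[C@@H](C=C)OC(=O)C(=C)[C@@H](OC(=O)C(C)C)CCC(=C)CO[Si](c1ccccc1)(c1ccccc1)C(C)(C)C | intermediate
21 | (5R)-3-[(1S)-4-{[(tert-butyldiphenylsilyl)oxy]methyl}-1-[(2-methylpropanoyl)oxy]pent-4-en-1-yl]-5-{(2R,3S)-4-methylidene-5-oxo-2-[(1E)-prop-1-en-1-yl]oxolan-3-yl}furan-2(5H)-one | C=C1C(=O)O[C@H](/C=C/C)[C@H]1[C@H]1C=C(C(=O)O1)[C@@H](OC(=O)C(C)C)CCC(=C)CO[Si](c1ccccc1)(c1ccccc1)C(C)(C)C | intermediate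
22 | (3S,6R,7S,8R)-14-[(tert-butyldiphenylsilyl)oxy]-3-[(2-methylpropanoyl)oxy]germacra-4,9,11(13)-triene-12,8:15,6-diolide (C9=C10 E by CIP, ring carbons cis) | C=C1C(=O)O[C@@H]2/C=C(/CO[Si](c4ccccc4)(c5ccccc5)C(C)(C)C)CC[C@H](OC(=O)C(C)C)C3=C[C@@H](OC3=O)[C@@H]12 | intermediate
23 | (3S,6R,7S,8R)-14-hydroxy-3-[(2-methylpropanoyl)oxy]germacra-4,9,11(13)-triene-12,8:15,6-diolide (CNP0322767.4) | C=C1C(=O)O[C@@H]2/C=C(/CO)CC[C@H](OC(=O)C(C)C)C3=C[C@@H](OC3=O)[C@@H]12 | target

**Totals and risk**

Total step count: 14. Longest linear sequence: 9 steps (steps 6–14, from diol 9); the other branch (steps 1–5) joins at step 12.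

The three steps most likely to fail:

Step 10 (the new acyloxylation). Branched-versus-linear regioselectivity and the enantioselectivity are unproven for a carboxylate nucleophile on a β-alkyl carbonate. The fallback uses known chemistry, sets out from 15 and comes back at 18. Racemic 15 is resolved by lipase-catalysed acetylation (Pseudomonas cepacia lipase, vinyl acetate, hexane, 30 °C). By the usual size rule the (3R) alcohol is acetylated to tert-butyl (3R)-3-(acetyloxy)-7-[(tert-butyldiphenylsilyl)oxy]-2,6-dimethylideneheptanoate F2, which is separated, leaving tert-butyl (3S)-7-[(tert-butyldiphenylsilyl)oxy]-3-hydroxy-2,6-dimethylideneheptanoate F1. F1 is acylated with isobutyric anhydride, Et3N and catalytic DMAP at 0 °C to give 18.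

Step 12 (Mitsunobu union). The alcohol is β-branched and allylic, so SN2′ attack at the vinyl terminus, elimination or translactonisation of 8 can compete, and the step relies on the anti outcome of step 5. The fallback sets out from 8 and comes back at 20; it sets C6 by reduction and couples with retention. Dess–Martin periodinane (CH2Cl2, NaHCO3, 0 °C) oxidises 8 to (4S,5R)-3-methylidene-4-(prop-2-enoyl)-5-[(1E)-prop-1-en-1-yl]oxolan-2-one F3. Corey–Bakshi–Shibata reduction ((R)-Me-CBS, catecholborane, PhMe, −78 °C, vinyl acting as the large group; the antipodal catalyst if the branched carbon dominates) gives (4R,5R)-4-[(1R)-1-hydroxyprop-2-en-1-yl]-3-methylidene-5-[(1E)-prop-1-en-1-yl]oxolan-2-one F4. F4 is esterified with 19 with retention (DIC, DMAP 5 mol %, CH2Cl2, 0 °C) to give 20.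

Step 13 (ten-membered ring closure). It forms a trisubstituted olefin in a strained bicyclic frame next to a bulky silyl ether, and oligomerisation or the wrong olefin geometry can win. The fallback sets out from 20 and comes back at 23; it reverses the end-game so that the ring is closed last on the unprotected substrate, where the free allylic hydroxyl assists carbene loading at the neighbouring 1,1-disubstituted olefin and the silyl bulk is gone. HF·pyridine (THF, 0 °C) converts 20 into (1R)-1-{(2R,3R)-4-methylidene-5-oxo-2-[(1E)-prop-1-en-1-yl]oxolan-3-yl}prop-2-en-1-yl (3S)-7-hydroxy-2,6-dimethylidene-3-[(2-methylpropanoyl)oxy]heptanoate F5. Tandem metathesis as in step 13 then passes through (5R)-3-[(1S)-4-(hydroxymethyl)-1-[(2-methylpropanoyl)oxy]pent-4-en-1-yl]-5-{(2R,3S)-4-methylidene-5-oxo-2-[(1E)-prop-1-en-1-yl]oxolan-3-yl}furan-2(5H)-one F6, which is not isolated, and closes directly to 23.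

**Further compounds**

F1 | step 10 | tert-butyl (3S)-7-[(tert-butyldiphenylsilyl)oxy]-3-hydroxy-2,6-dimethylideneheptanoate | O[C@@H](CCC(=C)CO[Si](c1ccccc1)(c1ccccc1)C(C)(C)C)C(=C)C(=O)OC(C)(C)C
F2 | step 10 | tert-butyl (3R)-3-(acetyloxy)-7-[(tert-butyldiphenylsilyl)oxy]-2,6-dimethylideneheptanoate | CC(=O)O[C@H](CCC(=C)CO[Si](c1ccccc1)(c1ccccc1)C(C)(C)C)C(=C)C(=O)OC(C)(C)C
F3 | step 12 | (4S,5R)-3-methylidene-4-(prop-2-enoyl)-5-[(1E)-prop-1-en-1-yl]oxolan-2-one | C=C1C(=O)O[C@H](/C=C/C)[C@H]1C(=O)C=C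
F4 | step 12 | (4R,5R)-4-[(1R)-1-hydroxyprop-2-en-1-yl]-3-methylidene-5-[(1E)-prop-1-en-1-yl]oxolan-2-one | C=C1C(=O)O[C@H](/C=C/C)[C@H]1[C@H](O)C=C
F5 | step 13 | (1R)-1-{(2R,3R)-4-methylidene-5-oxo-2-[(1E)-prop-1-en-1-yl]oxolan-3-yl}prop-2-en-1-yl (3S)-7-hydroxy-2,6-dimethylidene-3-[(2-methylpropanoyl)oxy]heptanoate | C=C1C(=O)O[C@H](/C=C/C)[C@H]1[C@@H](C=C)OC(=O)C(=C)[C@@H](OC(=O)C(C)C)CCC(=C)CO
F6 | step 13 | (5R)-3-[(1S)-4-(hydroxymethyl)-1-[(2-methylpropanoyl)oxy]pent-4-en-1-yl]-5-{(2R,3S)-4-methylidene-5-oxo-2-[(1E)-prop-1-en-1-yl]oxolan-3-yl}furan-2(5H)-one | C=C1C(=O)O[C@H](/C=C/C)[C@H]1[C@H]1C=C(C(=O)O1)[C@@H](OC(=O)C(C)C)CCC(=C)CO
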